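East keeps 79% of its substrate after 40.0 h, and north-east keeps 45% after 25.0 h.

| setting | east | north-east | blue | green |
|---|---|---|---|---|
| substrate | 2 M | 2 M | 2.5 M | 1.7 M |
| temperature | 20 °C | 35 °C |  |  |
| remark | run made earlier | run made earlier | at 25 °C throughout | at 25 °C until 30 h, from then on at 45 °C |
| time |  |  | 2.5 d | 2.5 d |

| run | time / h | target / % | substrate / % |
|---|---|---|---|
| east | 8.00 | 0 | 95 |
| east | 15.0 | 2 | 89 |
| east | 20.0 | 3 | 89 |
| east | 30.0 | 3 | 83 |
| east | 40.0 | 4 | 79 |
| north-east | 5.00 | 0 | 83 |
| north-east | 10.0 | 7 | 68 |
| north-east | 12.0 | 8 | 66 |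
| north-east | 20.0 | 13 | 56 |
| north-east | 25.0 | 15 | 45 |

(standard deviation of a reading: 2 percentage points)

- the analysis behind the earlier runs scatters by 2 percentage points, standard deviation
- a reading or a percentage of target counts all its forms, free or not
- a reading of substrate is of its free form alone

- which one finishes higher in amount of target, in percent of the substrate charged ("neither" within 2 percentage points) (blue / green / neither)
- amount of target at the end, in percent of the substrate charged, blue
- amount of target at the end, in percent of the substrate charged, green

Both runs start at c(substrate) = 2 M, so the order in substrate cannot be read, and I assume a first-order loss. That gives 0.00589 h⁻¹ at 20 °C and 0.0319 h⁻¹ at 35 °C, a factor of 5.42. I stretch that factor evenly over the degrees, so I take 0.0104 h⁻¹ at 25 °C and 0.0986 h⁻¹ at 45 °C as my estimates.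

Two times matter for green: its loss time when hot, 10.1 h, and its hot hold, 30.0 h. Their ratio is 2.96, the hold counted in loss times. Blue's whole run counts 0.621 loss times. Because green's hold counts more than that, I put green ahead. My reckoning leaves green 3.81% of its substrate.

The forecast also says green, with blue at 13% (8% to 20%) and green at 43% (24% to 66%). Its ground for green's hot stage is that it “consumes nearly everything”.

The flask gives green, with blue at 12.2% and green at 21.6%, which is below the forecast's range.

    substrate + target ⇌ idle adduct, settled at all times (K = 4.40 M⁻¹, ΔH = −38.0 kJ mol⁻¹)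
    substrate ⇌ intermediate (K = 0.580, k = 3.40 × 10⁻⁶ s⁻¹, Ea = 97.0 kJ mol⁻¹, ΔH = −1.00 kJ mol⁻¹)
    crystals ⇌ target, rate k3*(cs3 - [target]) while solid is left; crystals form when [target] > cs3 (solubility = 0.840 M, k = 4.20 × 10⁻⁵ s⁻¹)
    intermediate ⇌ target (K = 0.550, k = 3.70 × 10⁻⁶ s⁻¹, Ea = 97.0 kJ mol⁻¹, ΔH = −12.0 kJ mol⁻¹)
    (constants at 25 °C)

Green ends with 42.6% of its substrate, not my 3.81%. My count treats the loss as one-way, but in green at 45 °C the step between substrate and intermediate, taken by itself, has a relaxation half-life of 0.0728 d both ways together, shorter than green's hold. At its end green stands at equilibrium, which is thermodynamic control. The neighbouring flask is green left until 10 d. Its hold counts 20.7 loss times, more than green's. It ends with 42.5% substrate and 21.6% target.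

The numbers in the tables were computed on assumed constants; noise was put on by code.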